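## Structural features

Dictyoceratin A is a trans-fused decalin (ring A: C1–C5 and C10; ring B: C5–C10) whose C9 is tied through the benzylic carbon C15 to C1' of a tetrasubstituted arene that carries a methyl ester on C3' and free hydroxyls on C5' and C6'. Ring A bears an exocyclic methylene (C4=C11) directly beside the quaternary C5 (methyl C12, β). Ring B bears an equatorial β-methyl (C13) on C8 and, on the quaternary C9, an axial β-methyl (C14) and the equatorial α-arylmethyl arm. The four stereocentres are contiguous (C8–C9–C10–C5; 8S,9R,10S,5S), and the two quaternary carbons flank the C10 methine, whose hydrogen is α, so the C14 and C12 methyls are 1,3-diaxial. The fragile groups are the catechol (oxidised to the ortho-quinone by air under base and by one-electron oxidants), the 1,1-disubstituted alkene (protonated by Brønsted acid, after which it moves to C3=C4 or starts methyl shifts) and the methyl ester (lost to hydride reagents). The real difficulty is C9, a quaternary centre wedged between the tertiary C8 and C10 and two bonds from a second quaternary centre, while the alkene must end in the less stable exocyclic position. The key step uses the fact that C9 lies next to C8 and carries two one-carbon substituents: C9 can be the α-carbon of a β-keto ester with C8 as ketone carbon, C14 as ester carbon and C15 already attached. Its radical can bond to C10 of a C5=C10 alkene (ring B), and the C5 radical to C4 of a C4≡C11 alkyne (ring A), which leaves C11 as exactly the exocyclic methylene.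

## Logic of the disconnections

**26 ⇒ 24 (through 25).** The two aryl O–CH2 acetal bonds on O5' and O6' are cut. The free catechol would not survive the one-electron oxidant of the key step or basic steps in air, so it is masked from 12 to 24. Nothing is gained in skeleton, but the functionality becomes robust. The forward step must work without Brønsted acid, because C4=C11 of 24 is protonated on the same time scale as an aryl acetal is hydrolysed.

**24 ⇒ 23.** The C3'–carbonyl bond is cut. An arene ester cannot pass the hydride steps 13 and 16, whereas bromine is inert to the radical step, the ylide and the hydrides and already sits at the right carbon of 10. The forward step is a carbonylation that must leave the alkene and the acetals alone.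

**23 ⇒ 22 ⇒ 21.** The C–H bonds of the C13 and C14 methyls are traced back to C–O bonds. Both one-carbon arms arrive in oxidised form, and the diol 21 is where they meet. The demand is hydride substitution at the neopentyl C14.

**21 ⇒ 18 ⇒ 17 ⇒ 16.** The C8–C13 bond is cut to the C8 ketone, and C14 is traced to the ester carbon. C14 is reduced before the C13 aldehyde is unmasked so that 19 can close to 20, a ring that exists only with C13 on the β face. C8 is then fixed by a cis ring fusion and not by the small equatorial preference of a formyl group next to a quaternary carbon. This removes the C8 stereocentre from the problem and leaves 16 with three. The demand is olefination of a ketone flanked by a quaternary carbon.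

**16 ⇒ 15.** C9–C10 and C4–C5 are cut. Two rings, three stereocentres and both quaternary carbons fall back to an acyclic keto ester whose only stereochemical elements are an E-alkene and a removable auxiliary. The forward step needs the radical at C5 to live long enough to reach the alkyne, and it needs face control at C9.

**15 ⇒ 9 + 14.** The C9–C15 bond is cut at the most acidic carbon of 9, opposite a benzylic electrophile. The arene is separated from the chain. Mono C-alkylation is required; the configuration created at C9 is irrelevant.

**9 ⇒ 8 + 5.** The C6–C7 bond is cut between the terminal carbanion of a dianion and an allylic bromide. The forward step must alkylate without allylic transposition and must tolerate the alkyne C–H.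

**8 ⇒ 6 + 7; 5 ⇒ 4 ⇒ 3 ⇒ 1; 14 ⇒ 13 ⇒ 12 ⇒ 11 ⇒ 10.** The ester C–O bond of 8 is cut to the auxiliary alcohol and an acetylketene source. The C5=C10 double bond of 3 is cut by a Wittig disconnection, whose stabilised ylide secures the E-geometry the cascade needs. The arene series is functional-group change only, the one real operation being exchange of the methyl ether for an acetal.

## Other disconnections considered

**Alternative 1:** The C9–C14 and C5–C12 methyl bonds are traced back to methyl groups on C10 and C4 of a drimane, so the skeleton comes from aryl drimene A2, itself derived from (+)-sclareolide A3. In the forward key step, acid protonates the C8 exocyclic methylene of A2. Four suprafacial 1,2-shifts then run along the anti-periplanar array of the trans-decalin (H9 to C8, the C10 methyl to C9, H5 to C10, the axial C4 methyl to C5), and loss of H3 gives the 3-ene A1.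
- In its favour: all four stereocentres are transferred stereospecifically from the chiral pool, no auxiliary is needed, and the arene can carry its ester from the start because no hydride step follows. On stereochemical security and on step count up to A1 this alternative is better than the chosen plan.
- Against it here: the cascade ends by loss of a ring proton, so A1 holds the trisubstituted C3=C4 alkene and not the exocyclic one. The cation may also stop at C10 or be trapped by the arene. Moving the alkene out of the ring is contra-thermodynamic and would cost several steps of allylic functionalisation and deoxygenation with their own regiochemical questions.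
- Comparison: the chosen plan is longer and uses a stoichiometric auxiliary, but its alkyne termination delivers C4=C11 directly, which is the one feature the shift cascade cannot control.

**Alternative 2:** The C8–C9 bond is cut. In the forward key step the secondary C8 radical, made from iodide A5 in a stannane chain, adds 6-exo-trig to C9 of the (E)-styrene held on C10, and the benzylic C15 radical is reduced to give ketone A4.
- In its favour: the C4 carbonyl stands in for the methylene until a final Wittig methylenation, so no acid-sensitive alkene is carried through the synthesis, and the arene keeps its ester throughout. On both points it is better than the chosen plan. The trans relation of C5 and C10 comes from conjugate addition followed by enolate alkylation anti to the new C10 substituent, which is as reliable as the chair cascade (equal). A catalytic asymmetric conjugate addition would be more economical than a stoichiometric auxiliary (better).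
- Against it here: the ring closure must form the most crowded bond of the molecule by attack on the fully substituted end of a trisubstituted styrene. This is slow, so direct reduction of the C8 radical and 1,5-hydrogen shifts compete. C8 and C9 are created together, and the C9 configuration rests on the small difference between a methyl and an arylmethyl group on the styrene; nothing comparable to the fixed radical geometry of the chosen step controls it.
- Comparison: step counts are similar; the weakness is stereocontrol at the very centre that defines the target.

**Alternative 3:** The C5–C10 and C3–C4 bonds are cut. In the forward key step trienal A7, with its (E)-enal (C4=C5) and (E)-diene (C10=C1–C2=C3) joined by the C6–C9 tether, undergoes intramolecular Diels–Alder reaction to cycloadduct A6.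
- In its favour: both rings and the C5/C10 centres form in one redox-neutral step, and an ester-bearing arene is tolerated (better than the chosen plan on that point). In the number of rings and skeletal bonds made by the key step it is the equal of the chosen plan.
- Against it here: the C8/C9 diad, the hardest stereochemical element, must be made in an open chain before the cycloaddition, where no ring helps; the difficulty is moved, not solved. The dienophile carbon C5 is fully substituted, so the reaction should be sluggish and may need Lewis-acid activation that the acetals tolerate poorly. The trans/cis fusion preference for this tether is modest, and facial control must be relayed from C9 alone. Afterwards C1=C2 must be hydrogenated selectively and the formyl group turned into the methylene by reduction and elimination, about four further steps.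
- Comparison: weaker in stereocontrol and longer than the chosen plan.

Key step: step 11

Assumption: the phenyl ring of the auxiliary is taken to cover the face of the ester-conjugated C9 radical on the side of the auxiliary's C2; the antipode used is whichever lets C10 bond to the face leading to (5S,9R,10R)-16.

Abbreviations in names: Ar = 5-bromo-2,3-bis(methoxymethoxy)phenyl; R* = 5-methyl-2-(2-phenylpropan-2-yl)cyclohexyl (8-phenylmenthyl); decalin locants C1–C15 as under Structural features.

## Steps

Step 1
Reactants: 1 5-hexyn-1-ol
Product: 3 ethyl (E)-2-methyloct-2-en-7-ynoate, via 5-hexynal 2 (not isolated)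
Conditions: Dess–Martin periodinane, Ph3P=C(CH3)CO2Et, CH2Cl2, rt
Reagents that add atoms: ethyl 2-(triphenylphosphoranylidene)propanoate, CCOC(=O)C(C)=P(c1ccccc1)(c1ccccc1)c1ccccc1
Why: Dess–Martin oxidation gives the volatile aldehyde 2, which is trapped in the same flask by the stabilised phosphorane (Wittig reaction). The ester-stabilised, α-branched ylide reacts under thermodynamic control and should give the E-alkene, which places the future C1 and C6 trans as the chair cyclisation requires.

Step 2
Reactants: 3 ethyl (E)-2-methyloct-2-en-7-ynoate
Product: 4 (E)-2-methyloct-2-en-7-yn-1-ol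
Conditions: i-Bu2AlH, CH2Cl2, −78 → 0 °C; aq. KNaC4H4O6
Reagents that add atoms: none
Why: 1,2-Reduction of an α,β-unsaturated ester to the allylic alcohol with i-Bu2AlH in the cold leaves the terminal alkyne and the alkene geometry untouched.

Step 3
Reactants: 4 (E)-2-methyloct-2-en-7-yn-1-ol
Product: 5 (E)-8-bromo-7-methyloct-6-en-1-yne
Conditions: CBr4, PPh3, CH2Cl2, 0 °C
Reagents that add atoms: tetrabromomethane, BrC(Br)(Br)Br
Why: Appel bromination of a primary allylic alcohol goes by direct displacement at the CH2 of the alkoxyphosphonium ion under neutral conditions, so neither allylic transposition nor E/Z scrambling is expected.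

Step 4
Reactants: 6 8-phenylmenthol (the antipode that leads to 16 in step 11); 7 2,2,6-trimethyl-4H-1,3-dioxin-4-one
Product: 8 R* 3-oxobutanoate
Conditions: xylene, 135 °C, acetone distilled off
Reagents that add atoms: none
Why: Thermal retro-[4+2] fragmentation of 7 releases acetone and acetylketene, which acylates even a hindered secondary alcohol (acetoacetylation). No acid or base is present that could affect the auxiliary.

Step 5
Reactants: 8 R* 3-oxobutanoate; 5 (E)-8-bromo-7-methyloct-6-en-1-yne
Product: 9 R* (E)-6-methyl-3-oxododec-6-en-11-ynoate
Conditions: NaH, THF, 0 °C; n-BuLi, 0 °C; 5, −78 → 0 °C; AcOH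
Reagents that add atoms: none
Why: γ-Alkylation of an acetoacetate dianion: the second deprotonation creates the more reactive terminal carbanion (the future C7), which should displace the allylic bromide at its CH2 faster than it exchanges a proton with the remote alkyne. This forms the C6–C7 bond.

Step 6
Reactants: 10 5-bromo-2-hydroxy-3-methoxybenzaldehyde
Product: 11 5-bromo-2,3-dihydroxybenzaldehyde
Conditions: BBr3, CH2Cl2, −78 °C → rt; H2O
Reagents that add atoms: none
Why: BBr3 cleaves the aryl methyl ether by bromide attack on the methyl group of the boron-complexed ether. The aldehyde and the aryl bromide are untouched at this temperature.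

Step 7
Reactants: 11 5-bromo-2,3-dihydroxybenzaldehyde
Product: 12 5-bromo-2,3-bis(methoxymethoxy)benzaldehyde
Conditions: MeOCH2Cl, i-Pr2NEt, CH2Cl2, 0 °C → rt
Reagents that add atoms: chloromethyl methyl ether, COCCl
Why: Williamson-type O-alkylation of both phenols by the reactive α-chloro ether. The resulting acetals resist the bases, ylide, hydrides and the one-electron oxidant still to come.

Step 8
Reactants: 12 5-bromo-2,3-bis(methoxymethoxy)benzaldehyde
Product: 13 [5-bromo-2,3-bis(methoxymethoxy)phenyl]methanol
Conditions: NaBH4, MeOH, 0 °C
Reagents that add atoms: none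
Why: Borohydride reduction of the aldehyde; the aryl bromide and the acetals are inert.

Step 9
Reactants: 13 [5-bromo-2,3-bis(methoxymethoxy)phenyl]methanol
Product: 14 5-bromo-1-(bromomethyl)-2,3-bis(methoxymethoxy)benzene
Conditions: CBr4, PPh3, CH2Cl2, 0 °C
Reagents that add atoms: tetrabromomethane, BrC(Br)(Br)Br
Why: Appel bromination of a benzylic alcohol under neutral conditions avoids the acid that would cleave the methoxymethyl ethers. The bromide is used directly.

Step 10
Reactants: 9 R* (E)-6-methyl-3-oxododec-6-en-11-ynoate; 14 5-bromo-1-(bromomethyl)-2,3-bis(methoxymethoxy)benzene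
Product: 15 R* (E)-2-(ArCH2)-6-methyl-3-oxododec-6-en-11-ynoate (both C2 epimers)
Conditions: K2CO3, acetone, rt → 45 °C
Reagents that add atoms: none
Why: C-Alkylation of the β-keto ester enolate by a benzylic bromide under mild carbonate conditions forms the C9–C15 bond; the mono-alkylated product is more hindered and less acidic, which limits a second alkylation. Both epimers at the new centre are acceptable because that carbon becomes planar in step 11.

Step 11
Reactants: 15 R* (E)-2-(ArCH2)-6-methyl-3-oxododec-6-en-11-ynoate
Product: 16 R* (5S,9R,10R)-9-(ArCH2)-5-methyl-4-methylidene-8-oxo-trans-decalin-9-carboxylate (ester axial β; ArCH2 equatorial α; H10 α; 5-CH3 β)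
Conditions: Mn(OAc)3·2H2O (2.2 equiv), degassed EtOH, 25 → 45 °C
Reagents that add atoms: none
Why: The reaction type is the oxidative free-radical cyclisation of an unsaturated α-substituted β-keto ester with manganese triacetate, run as a polyene cascade and ended on an alkyne. Trivalent manganese enolises 15 and oxidises it to the electrophilic tertiary C9 radical; 16 has no hydrogen on C9 and is not oxidised further. Ring B closes 6-endo-trig (C9 onto C10, the less substituted end of the alkene) through a chair and ring A closes 6-exo-dig (tertiary C5 radical onto C4); the C11 vinyl radical takes hydrogen from ethanol, and the hydroxyethyl radical so formed uses the second equivalent of oxidant. C10 and C5 are set by anti addition across the E-alkene in the chair–chair array, which gives the trans fusion with H10 and the C5 methyl on opposite faces. C9 is set by the geometry of the unchelated radical, in which the ester lies anti to the C8 carbonyl oxygen and therefore ends axial, syn to the C5 methyl, with the arylmethyl arm equatorial. The absolute sense comes from the auxiliary, whose phenyl ring stacks over one face of the ester-conjugated radical so that C10 bonds to the open face. The step needs the C5 radical to cyclise before it is oxidised or reduced: no Cu(OAc)2 is added (divalent copper would oxidise this tertiary radical to an alkene), ethanol serves as hydrogen donor for the vinyl radical only, and the equatorial arylmethyl arm cannot reach C5, so the arene does not compete with the alkyne. No chelating Lewis acid is added, since a chelated radical with the ester syn to the ketone would reverse both the relative configuration at C9 and the facial sense.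

Step 12
Reactants: 16 R* (5S,9R,10R)-9-(ArCH2)-5-methyl-4-methylidene-8-oxo-trans-decalin-9-carboxylate
Product: 17 R* (5S,9R,10R)-9-(ArCH2)-8-(methoxymethylidene)-5-methyl-4-methylidene-trans-decalin-9-carboxylate (E/Z mixture at C8=C13)
Conditions: [Ph3PCH2OMe]Cl, KN(SiMe3)2, THF, 0 °C; then 16, 0 → 50 °C
Reagents that add atoms: (methoxymethyl)triphenylphosphonium chloride, COC[P+](c1ccccc1)(c1ccccc1)c1ccccc1.[Cl-]
Why: Wittig methoxymethylenation adds C13. The ylide is made with a non-nucleophilic amide base so that no alkoxide can open the non-enolisable β-keto ester by retro-Claisen cleavage. C9 has no hydrogen and cannot epimerise, and the enol ether geometry is irrelevant.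

Step 13
Reactants: 17 R* (5S,9R,10R)-9-(ArCH2)-8-(methoxymethylidene)-5-methyl-4-methylidene-trans-decalin-9-carboxylate
Product: 18 (5S,9R,10R)-[9-(ArCH2)-8-(methoxymethylidene)-5-methyl-4-methylidene-trans-decalin-9-yl]methanol
Conditions: LiAlH4, THF, 0 → 40 °C; aq. NaOH work-up
Reagents that add atoms: none
Why: LiAlH4 reduces the hindered ester to the neopentyl alcohol and releases the auxiliary for recovery; the enol ether, aryl bromide, acetals and alkene do not react at this temperature. Reducing C14 before the aldehyde is unmasked is what allows ring-fusion control at C8 in step 14.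

Step 14
Reactants: 18 (5S,9R,10R)-[9-(ArCH2)-8-(methoxymethylidene)-5-methyl-4-methylidene-trans-decalin-9-yl]methanol
Product: 21 (5S,8S,9R,10R)-9-(ArCH2)-8,9-bis(hydroxymethyl)-5-methyl-4-methylidene-trans-decalin (both CH2OH β), via C8-epimeric hydroxy aldehyde 19 (not isolated), via cis-fused lactol 20 (not isolated)
Conditions: 0.5 M HCl, THF–H2O, rt; K2CO3, MeOH, rt; NaBH4, 0 °C
Reagents that add atoms: water, O
Why: Enol ether hydrolysis in dilute acid is orders of magnitude faster than protonation of the isolated alkene or hydrolysis of the aryl acetals. Under carbonate the hydroxy aldehyde 19 epimerises at C8 through its enolate and drains into lactol 20, which can form only when the formyl group is β (equatorial, gauche to the axial C14 hydroxymethyl), so C8 is fixed by the cis ring fusion. NaBH4 then reduces the lactol through its open form faster than that form can epimerise.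

Step 15
Reactants: 21 (5S,8S,9R,10R)-9-(ArCH2)-8,9-bis(hydroxymethyl)-5-methyl-4-methylidene-trans-decalin
Product: 22 (5S,8S,9R,10R)-9-(ArCH2)-8,9-bis(methanesulfonyloxymethyl)-5-methyl-4-methylidene-trans-decalin
Conditions: MeSO2Cl, Et3N, CH2Cl2, −10 → 0 °C
Reagents that add atoms: methanesulfonyl chloride, CS(=O)(=O)Cl
Why: Sulfonylation through sulfene is fast for both primary alcohols, so the bis-mesylate should form before the free neopentyl hydroxyl can displace the first mesylate to give a tetrahydrofuran.

Step 16
Reactants: 22 (5S,8S,9R,10R)-9-(ArCH2)-8,9-bis(methanesulfonyloxymethyl)-5-methyl-4-methylidene-trans-decalin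
Product: 23 (5S,8S,9R,10S)-9-(ArCH2)-5,8,9-trimethyl-4-methylidene-trans-decalin
Conditions: LiEt3BH, THF, 0 → 65 °C
Reagents that add atoms: none
Why: LiEt3BH is the most nucleophilic of the common hydrides and displaces primary sulfonates directly. The unhindered C13 mesylate should react in the cold and the neopentyl C14 mesylate on heating. No stereocentre is touched; aryl bromide, acetals and alkene are inert.

Step 17
Reactants: 23 (5S,8S,9R,10S)-9-(ArCH2)-5,8,9-trimethyl-4-methylidene-trans-decalin
Product: 24 methyl 3-{[(5S,8S,9R,10S)-5,8,9-trimethyl-4-methylidene-trans-decalin-9-yl]methyl}-4,5-bis(methoxymethoxy)benzoate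
Conditions: Pd(OAc)2 (5 mol %), Xantphos, CO (1 atm), Et3N, MeOH–toluene, 75 °C
Reagents that add atoms: carbon monoxide, [C-]#[O+]; methanol, CO
Why: Carbonylative esterification of an aryl bromide: zerovalent palladium formed in the flask from Pd(OAc)2 inserts into the C–Br bond, CO inserts, and methanol cleaves the acyl complex; the wide-bite-angle diphosphine allows atmospheric CO pressure. Triethylamine keeps the medium basic, so the alkene should not undergo hydroesterification.

Step 18
Reactants: 24 methyl 3-{[(5S,8S,9R,10S)-5,8,9-trimethyl-4-methylidene-trans-decalin-9-yl]methyl}-4,5-bis(methoxymethoxy)benzoate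
Product: 26 dictyoceratin A (methyl 3-{[(5S,8S,9R,10S)-5,8,9-trimethyl-4-methylidene-trans-decalin-9-yl]methyl}-4,5-dihydroxybenzoate), via bis(trimethylsilyl) ether 25 (not isolated)
Conditions: Me3SiOTf, 2,2'-bipyridyl, MeCN, 0 °C → rt; then H2O; under argon
Reagents that add atoms: none
Why: Silyl triflate–bipyridyl cleavage of aromatic methoxymethyl ethers: the bipyridyl-buffered silyl triflate passes the CH2OMe unit to bipyridyl and leaves the aryl silyl ethers 25, which water hydrolyses. No Brønsted acid is present, so the exocyclic alkene should stay in place and the methyl ester is untouched; air is excluded to protect the catechol.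

## Compound list

1 | 5-hexyn-1-ol | C#CCCCCO | starting material
2 | 5-hexynal | C#CCCCC=O | intermediate
3 | ethyl (E)-2-methyloct-2-en-7-ynoate | C#CCCC/C=C(\C)C(=O)OCC | intermediate
4 | (E)-2-methyloct-2-en-7-yn-1-ol | C#CCCC/C=C(\C)CO | intermediate
5 | (E)-8-bromo-7-methyloct-6-en-1-yne | C#CCCC/C=C(\C)CBr | intermediate
6 | 8-phenylmenthol (one enantiomer; the auxiliary is written and drawn without stereodescriptors throughout) | CC(C)(c1ccccc1)C1CCC(C)CC1O | starting material
7 | 2,2,6-trimethyl-4H-1,3-dioxin-4-one | CC1=CC(=O)OC(C)(C)O1 | starting material
8 | 8-phenylmenthyl 3-oxobutanoate | CC(=O)CC(=O)OC1CC(C)CCC1C(C)(C)c1ccccc1 | intermediate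
9 | 8-phenylmenthyl (E)-6-methyl-3-oxododec-6-en-11-ynoate | C#CCCC/C=C(\C)CCC(=O)CC(=O)OC1CC(C)CCC1C(C)(C)c1ccccc1 | intermediate
10 | 5-bromo-2-hydroxy-3-methoxybenzaldehyde | COc1cc(Br)cc(C=O)c1O | starting material
11 | 5-bromo-2,3-dihydroxybenzaldehyde | Oc1cc(Br)cc(C=O)c1O | intermediate
12 | 5-bromo-2,3-bis(methoxymethoxy)benzaldehyde | COCOc1cc(Br)cc(C=O)c1OCOC | intermediate
13 | [5-bromo-2,3-bis(methoxymethoxy)phenyl]methanol | COCOc1cc(Br)cc(CO)c1OCOC | intermediate
14 | 5-bromo-1-(bromomethyl)-2,3-bis(methoxymethoxy)benzene | COCOc1cc(Br)cc(CBr)c1OCOC | intermediate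
15 | 8-phenylmenthyl (E)-2-{[5-bromo-2,3-bis(methoxymethoxy)phenyl]methyl}-6-methyl-3-oxododec-6-en-11-ynoate (C2 epimers) | C#CCCC/C=C(\C)CCC(=O)C(Cc1cc(Br)cc(OCOC)c1OCOC)C(=O)OC1CC(C)CCC1C(C)(C)c1ccccc1 | intermediate
16 | 8-phenylmenthyl (5S,9R,10R)-9-(arylmethyl)-5-methyl-4-methylidene-8-oxo-trans-decalin-9-carboxylate (ester axial β) | C=C1CCC[C@H]2[C@](C(=O)OC3CC(C)CCC3C(C)(C)c3ccccc3)(Cc3cc(Br)cc(OCOC)c3OCOC)C(=O)CC[C@]12C | intermediate
17 | 8-phenylmenthyl (5S,9R,10R)-9-(arylmethyl)-8-(methoxymethylidene)-5-methyl-4-methylidene-trans-decalin-9-carboxylate (E/Z) | C=C1CCC[C@H]2[C@](C(=O)OC3CC(C)CCC3C(C)(C)c3ccccc3)(Cc3cc(Br)cc(OCOC)c3OCOC)C(=COC)CC[C@]12C | intermediate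
18 | (5S,9R,10R)-[9-(arylmethyl)-8-(methoxymethylidene)-5-methyl-4-methylidene-trans-decalin-9-yl]methanol | C=C1CCC[C@H]2[C@](CO)(Cc3cc(Br)cc(OCOC)c3OCOC)C(=COC)CC[C@]12C | intermediate
19 | (5S,9R,10R)-9-(arylmethyl)-9-(hydroxymethyl)-5-methyl-4-methylidene-trans-decalin-8-carbaldehyde (C8 epimers) | C=C1CCC[C@H]2[C@](CO)(Cc3cc(Br)cc(OCOC)c3OCOC)C(C=O)CC[C@]12C | intermediate
20 | cis-fused lactol C13(OH)–O–C14 across C8–C9 (5S,8S,9R,10R; H8 α; anomers) | C=C1CCC[C@H]2[C@@]3(Cc4cc(Br)cc(OCOC)c4OCOC)COC(O)[C@H]3CC[C@]12C | intermediate
21 | (5S,8S,9R,10R)-9-(arylmethyl)-8,9-bis(hydroxymethyl)-5-methyl-4-methylidene-trans-decalin | C=C1CCC[C@H]2[C@](CO)(Cc3cc(Br)cc(OCOC)c3OCOC)[C@@H](CO)CC[C@]12C | intermediate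
22 | bis(methanesulfonate) of 21 | C=C1CCC[C@H]2[C@](COS(C)(=O)=O)(Cc3cc(Br)cc(OCOC)c3OCOC)[C@@H](COS(C)(=O)=O)CC[C@]12C | intermediate
23 | (5S,8S,9R,10S)-9-{[5-bromo-2,3-bis(methoxymethoxy)phenyl]methyl}-5,8,9-trimethyl-4-methylidene-trans-decalin | C=C1CCC[C@H]2[C@](C)(Cc3cc(Br)cc(OCOC)c3OCOC)[C@@H](C)CC[C@]12C | intermediate
24 | methyl 3-{[(5S,8S,9R,10S)-5,8,9-trimethyl-4-methylidene-trans-decalin-9-yl]methyl}-4,5-bis(methoxymethoxy)benzoate | C=C1CCC[C@H]2[C@](C)(Cc3cc(C(=O)OC)cc(OCOC)c3OCOC)[C@@H](C)CC[C@]12C | intermediate
25 | methyl 3-{[(5S,8S,9R,10S)-5,8,9-trimethyl-4-methylidene-trans-decalin-9-yl]methyl}-4,5-bis(trimethylsilyloxy)benzoate | C=C1CCC[C@H]2[C@](C)(Cc3cc(C(=O)OC)cc(O[Si](C)(C)C)c3O[Si](C)(C)C)[C@@H](C)CC[C@]12C | intermediate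
26 | dictyoceratin A | C=C1CCC[C@H]2[C@](C)(Cc3cc(C(=O)OC)cc(O)c3O)[C@@H](C)CC[C@]12C | target

## Step count and least certain steps

Total step count: 18. Longest linear sequence: 13 steps (steps 6–18 from 10; equally steps 1–3, 5 and 10–18 from 1).

**Step 11 (key step).** The most likely failures are interception of the tertiary C5 radical (oxidation by trivalent manganese, or hydrogen abstraction) before the slower 6-exo-dig closure, sluggish enolisation of the hindered keto ester in ethanol, and erosion of facial selectivity if the ester leaves the stacked conformation. The fallback sets out from 15 and returns to 16. C9 is brominated (NaH, THF; N-bromosuccinimide, −78 °C) to give the tertiary α-bromo keto ester F1. The same C9 radical is then generated reductively under visible light (Ru(bpy)3Cl2 as catalyst, Hantzsch ester, i-Pr2NEt, DMF). With no oxidant in the flask the C5 radical has time to close onto the alkyne, the vinyl radical takes hydrogen from the dihydropyridine, and the aryl bromide lies beyond the reducing power of the catalyst.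

**Step 12.** Addition of the bulky ylide to a carbonyl flanked by the quaternary C9 may be slow, so that enolisation toward C7 and decay of the ylide take over and the ketone is returned. The fallback sets out from 16 and returns to 17 by a stepwise Horner–Wittig sequence. Ph2P(O)CH2OMe is lithiated with LiN(i-Pr)2 at −78 °C and added to the ketone, and the β-hydroxy phosphine oxide F2 is isolated. Its elimination with NaH in DMF then gives the enol ether. Addition and elimination are separated, the carbanion is smaller than the phosphorane, and the amide base cannot exchange with the aryl bromide.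

**Step 16.** At the neopentyl C14 the hydride may attack sulfur instead of carbon, which returns the alcohol, or substitution may stall. The fallback sets out from 22 and returns to 23 in two stages. LiEt3BH at 0 °C reduces only the unhindered sulfonate and gives the C13-methyl neopentyl mesylate F3. NaI and zinc dust in N,N'-dimethylpropyleneurea at 110 °C then exchange the sulfonate for iodide, a nucleophile that cannot be diverted to sulfur, and reduce the neopentyl iodide F4 in the same flask.

**Step 5.** Proton transfer from the alkyne C–H to the dianion may compete with alkylation and return 8. The fallback sets out from 4 and returns to 9 with the alkyne silylated. Alcohol 4 is treated with n-BuLi (2 equiv) and Me3SiCl to give the C,O-bis-silyl compound F5. Aqueous citric acid frees the alcohol F6, and CBr4/PPh3 gives the silylalkynyl bromide F7. The dianion of 8 is alkylated with F7 to the silylated keto ester F8, and K2CO3 in MeOH removes the alkynyl silicon to give 9.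

## Further compounds

F1 | step 11 | 8-phenylmenthyl (E)-2-bromo-2-{[5-bromo-2,3-bis(methoxymethoxy)phenyl]methyl}-6-methyl-3-oxododec-6-en-11-ynoate | C#CCCC/C=C(\C)CCC(=O)C(Br)(Cc1cc(Br)cc(OCOC)c1OCOC)C(=O)OC1CC(C)CCC1C(C)(C)c1ccccc1
F2 | step 12 | 8-hydroxy-8-[(diphenylphosphoryl)(methoxy)methyl] adduct of 16 (diastereomers) | C=C1CCC[C@H]2[C@](C(=O)OC3CC(C)CCC3C(C)(C)c3ccccc3)(Cc3cc(Br)cc(OCOC)c3OCOC)C(O)(C(OC)P(=O)(c3ccccc3)c3ccccc3)CC[C@]12C
F3 | step 16 | (5S,8S,9S,10R)-9-(arylmethyl)-9-(methanesulfonyloxymethyl)-5,8-dimethyl-4-methylidene-trans-decalin | C=C1CCC[C@H]2[C@](COS(C)(=O)=O)(Cc3cc(Br)cc(OCOC)c3OCOC)[C@@H](C)CC[C@]12C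
F4 | step 16 | (5S,8S,9S,10R)-9-(arylmethyl)-9-(iodomethyl)-5,8-dimethyl-4-methylidene-trans-decalin | C=C1CCC[C@H]2[C@](CI)(Cc3cc(Br)cc(OCOC)c3OCOC)[C@@H](C)CC[C@]12C
F5 | step 5 | (E)-trimethyl{[2-methyl-8-(trimethylsilyl)oct-2-en-7-yn-1-yl]oxy}silane | C[Si](C)(C)C#CCCC/C=C(\C)CO[Si](C)(C)C
F6 | step 5 | (E)-2-methyl-8-(trimethylsilyl)oct-2-en-7-yn-1-ol | C[Si](C)(C)C#CCCC/C=C(\C)CO
F7 | step 5 | (E)-(8-bromo-7-methyloct-6-en-1-yn-1-yl)trimethylsilane | C[Si](C)(C)C#CCCC/C=C(\C)CBr
F8 | step 5 | 8-phenylmenthyl (E)-6-methyl-3-oxo-12-(trimethylsilyl)dodec-6-en-11-ynoate | C[Si](C)(C)C#CCCC/C=C(\C)CCC(=O)CC(=O)OC1CC(C)CCC1C(C)(C)c1ccccc1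
A1 | alternative 1 | 3-ene isomer of the target skeleton with the catechol as cyclic carbonate | CC1=CCC[C@H]2[C@](C)(Cc3cc(C(=O)OC)cc4OC(=O)Oc34)[C@@H](C)CC[C@]12C
A2 | alternative 1 | 11-aryl-drim-8(12)-ene (5α-H, 9α-H, 10β-CH3; arene as cyclic carbonate with methyl ester) | C=C1CC[C@H]2C(C)(C)CCC[C@]2(C)[C@H]1Cc1cc(C(=O)OC)cc2OC(=O)Oc12
A3 | alternative 1 | (+)-sclareolide | CC1(C)CCC[C@@]2(C)[C@H]1CC[C@@]1(C)OC(=O)C[C@H]21
A4 | alternative 2 | C4 ketone corresponding to 24 | O=C1CCC[C@H]2[C@](C)(Cc3cc(C(=O)OC)cc(OCOC)c3OCOC)[C@@H](C)CC[C@]12C
A5 | alternative 2 | 2-(3-iodobutyl)-2-methyl-3-[(E)-1-aryl-prop-1-en-2-yl]cyclohexanone (trans; iodide epimers) | O=C1CCC[C@@H](/C(C)=C/c2cc(C(=O)OC)cc(OCOC)c2OCOC)[C@]1(C)CCC(C)I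
A6 | alternative 3 | cycloadduct with formyl on C4 and a C1=C2 alkene | O=C[C@H]1CC=C[C@H]2[C@](C)(Cc3cc(C(=O)OC)cc(OCOC)c3OCOC)[C@@H](C)CC[C@]12C
A7 | alternative 3 | (2E,8E)-7-(arylmethyl)-3,6,7-trimethylundeca-2,8,10-trienal | O=C/C=C(\C)CC[C@H](C)[C@@](C)(Cc1cc(C(=O)OC)cc(OCOC)c1OCOC)/C=C/C=C
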